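**Retrosynthetic overview**
1. The C–prenyl bond at the quaternary carbon of ring B is traced back to an O–prenyl bond: target 11 comes from the fully aromatic dimer ether 9 by a double [3,3] shift (para-Claisen–Cope) that ends on the acyl-bearing carbon para to the ether oxygen. The bond to make is therefore the aryl–O–prenyl C–O bond, placed on the 4-OH of ring B.
2. Methylene bridge: 9 comes from the ring A unit 3 (as its Mannich base / ortho-quinone methide) and the ring B prenyl ether 6.
3. 6 comes from 5 by site-selective etherification, and 5 from 2-methylphloroglucinol 4; 3 comes from 2, and 2 from phloroglucinol 1.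
4. Ring order: no ring is built. Both six-membered rings are bought as benzene rings; ring A stays aromatic, ring B is dearomatised in the last step, where the single stereocentre is set.

Assumption: 2-methylbenzene-1,3,5-triol is bought. The camphor-derived Eu(hfc)3 is commercially available in both mirror-image forms; whichever gives the (S) product is taken.

**Step 1**
Reactants: 1 phloroglucinol (benzene-1,3,5-triol)
Product: 2 phlorisobutyrophenone [2-methyl-1-(2,4,6-trihydroxyphenyl)propan-1-one]
Conditions: iPrCOCl (1.1 equiv), AlCl3 (3 equiv), PhNO2, 65 °C; aq HCl work-up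
Reagents that add atoms: isobutyryl chloride, CC(C)C(Cl)=O
Why: Friedel–Crafts C-acylation of the very electron-rich triol; the first acyl group deactivates the ring, so mono-acylation dominates.

**Step 2**
Reactants: 2 phlorisobutyrophenone
Product: 3 ring A unit [2-methyl-1-[2,4,6-trihydroxy-3-(3-methylbut-2-en-1-yl)phenyl]propan-1-one]
Conditions: prenyl bromide (1.0 equiv), 10 % aq KOH, 0 °C, 2 h
Reagents that add atoms: prenyl bromide (1-bromo-3-methylbut-2-ene), CC(C)=CCBr
Why: C-alkylation of the ambident phenoxide in water, where hydrogen bonding to oxygen steers the allylic bromide to a ring carbon between two oxygens (base-mediated C-prenylation of an acylphloroglucinol).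

**Step 3**
Reactants: 4 2-methylphloroglucinol (2-methylbenzene-1,3,5-triol)
Product: 5 3-methylphlorisobutyrophenone [2-methyl-1-(2,4,6-trihydroxy-3-methylphenyl)propan-1-one]
Conditions: iPrCOCl (1.1 equiv), AlCl3 (3 equiv), PhNO2, 65 °C; aq HCl work-up
Reagents that add atoms: isobutyryl chloride, CC(C)C(Cl)=O
Why: Friedel–Crafts C-acylation; the two free ring positions of 4 are equivalent, so only one ketone can form.

**Step 4**
Reactants: 5 3-methylphlorisobutyrophenone
Product: 6 ring B prenyl ether [1-{2,6-dihydroxy-3-methyl-4-[(3-methylbut-2-en-1-yl)oxy]phenyl}-2-methylpropan-1-one]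
Conditions: prenol (1.05 equiv), PPh3, DIAD, THF, 0 °C to rt
Reagents that add atoms: 3-methylbut-2-en-1-ol (prenol), CC(C)=CCO
Why: Mitsunobu etherification goes to the most acidic, non-chelated 4-OH (para to the ketone) while the two ortho OH groups are tied up in hydrogen bonds to the carbonyl; this C–O bond fixes that prenyl can later only come to rest on the para, acyl-bearing carbon.

**Step 5**
Reactants: 3 ring A unit; 6 ring B prenyl ether
Product: 9 methylene-bridged dimer prenyl ether (ring A triol joined by CH2 to the free ring carbon of 6), via Mannich base 7 (not isolated), via ortho-quinone methide 8 (not isolated)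
Conditions: 3, CH2(NMe2)2 (1.0 equiv), dioxane, rt, 1 h; then 6 (1.0 equiv), 60 °C, N2 sweep, 8 h
Reagents that add atoms: N,N,N',N'-tetramethylmethanediamine [bis(dimethylamino)methane], CN(C)CN(C)C
Why: Mannich aminomethylation at the only free ring carbon of 3, thermal loss of Me2NH to the ortho-quinone methide, and Michael (Friedel–Crafts-type) addition of the only free ring carbon of 6 followed by rearomatisation; putting the electrophilic carbon on one partner first prevents homodimers, and 60 °C is below the onset of the uncatalysed rearrangement of the prenyl ether.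

**Step 6**
Reactants: 9 methylene-bridged dimer prenyl ether
Product: 11 CNP0191741.1 (the 4S target), via ortho-dienone 10 (not isolated)
Conditions: Eu(hfc)3 = europium tris[3-(heptafluoropropylhydroxymethylene)camphorate] (15 mol %, the enantiomer that delivers the 4S target), 4 Å MS, ethanol-free CHCl3, 55 °C, 36 h; neutral work-up (no base, no amines)
Reagents that add atoms: none
Why: Proposed new method: an enantioselective para-Claisen–Cope rearrangement that ends on an acyl-bearing ring carbon, run under a chiral trivalent europium tris(β-diketonate); the oxophilic metal is held at two points, by the ether oxygen of ring B and the neighbouring phenol of ring A across the CH2 bridge (a site that exists only on the CH2-aryl side of the ether, which lets the camphorate ligands tell the two faces of ring B apart), and polarises the O–CH2 bond without ionising it; the prenyl unit swings over the open face to the methyl-bearing ortho carbon ([3,3], ortho-dienone 10, S at the new sp3 carbon), the metal stays on the newly formed ring ketone and so holds ring B in the 2,4-dienone form whose only 1,5-diene leads to the acyl-bearing para carbon, and a suprafacial Cope [3,3] shift on the same face sets the quaternary stereocentre as S with the normal prenyl end attached, after which the product relaxes to the hydrogen-bonded bis-enol and leaves the metal; closest known reaction type: the racemic para-Claisen–Cope rearrangement of aryl prenyl ethers catalysed by the achiral analogue Eu(fod)3, and chiral-Lewis-acid-controlled aromatic Claisen rearrangements.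

**Compound list**
1 | benzene-1,3,5-triol (phloroglucinol) | Oc1cc(O)cc(O)c1 | starting material
2 | 2-methyl-1-(2,4,6-trihydroxyphenyl)propan-1-one | CC(C)C(=O)c1c(O)cc(O)cc1O | intermediate
3 | 2-methyl-1-[2,4,6-trihydroxy-3-(3-methylbut-2-en-1-yl)phenyl]propan-1-one | CC(C)=CCc1c(O)cc(O)c(C(=O)C(C)C)c1O | intermediate
4 | 2-methylbenzene-1,3,5-triol (2-methylphloroglucinol) | Cc1c(O)cc(O)cc1O | starting material
5 | 2-methyl-1-(2,4,6-trihydroxy-3-methylphenyl)propan-1-one | CC(C)C(=O)c1c(O)cc(O)c(C)c1O | intermediate
6 | 1-{2,6-dihydroxy-3-methyl-4-[(3-methylbut-2-en-1-yl)oxy]phenyl}-2-methylpropan-1-one | CC(C)C(=O)c1c(O)cc(OCC=C(C)C)c(C)c1O | intermediate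
7 | 1-{3-[(dimethylamino)methyl]-2,4,6-trihydroxy-5-(3-methylbut-2-en-1-yl)phenyl}-2-methylpropan-1-one | CC(C)=CCc1c(O)c(CN(C)C)c(O)c(C(=O)C(C)C)c1O | intermediate (not isolated)
8 | 3,5-dihydroxy-6-methylidene-2-(3-methylbut-2-en-1-yl)-4-(2-methylpropanoyl)cyclohexa-2,4-dien-1-one | C=C1C(=O)C(CC=C(C)C)=C(O)C(C(=O)C(C)C)=C1O | intermediate (not isolated)
9 | 1-[3-({2,4-dihydroxy-5-methyl-3-(2-methylpropanoyl)-6-[(3-methylbut-2-en-1-yl)oxy]phenyl}methyl)-2,4,6-trihydroxy-5-(3-methylbut-2-en-1-yl)phenyl]-2-methylpropan-1-one | CC(C)=CCc1c(O)c(Cc2c(O)c(C(=O)C(C)C)c(O)c(C)c2OCC=C(C)C)c(O)c(C(=O)C(C)C)c1O | intermediate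
10 | (6S)-3,5-dihydroxy-6-methyl-6-(2-methylbut-3-en-2-yl)-4-(2-methylpropanoyl)-2-{[2,4,6-trihydroxy-3-(2-methylpropanoyl)-5-(3-methylbut-2-en-1-yl)phenyl]methyl}cyclohexa-2,4-dien-1-one | O=C1C(Cc2c(O)c(CC=C(C)C)c(O)c(C(=O)C(C)C)c2O)=C(O)C(C(=O)C(C)C)=C(O)[C@]1(C)C(C)(C)C=C | intermediate (not isolated)
11 | (4S)-3,5-dihydroxy-2-methyl-4-(3-methylbut-2-en-1-yl)-4-(2-methylpropanoyl)-6-{[2,4,6-trihydroxy-3-(2-methylpropanoyl)-5-(3-methylbut-2-en-1-yl)phenyl]methyl}cyclohexa-2,5-dien-1-one (CNP0191741.1) | CC(C)=CCc1c(O)c(CC2=C(O)[C@@](CC=C(C)C)(C(=O)C(C)C)C(O)=C(C)C2=O)c(O)c(C(=O)C(C)C)c1O | target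

**Totals**
Total steps: 6. Longest linear sequence: 4 steps (4 → 5 → 6 → 9 → 11; the branch 1 → 2 → 3 → 9 → 11 is equally long).

**Steps most likely to fail**

Step 6 (the proposed new step). Three things can go wrong. Chiral trivalent europium diketonates are weak inducers, so the ee may be low. After proton shifts in the ortho-dienone, the prenyl group may leak to the CH2-bearing ring carbon instead of the acyl-bearing one. The acyl group on the new quaternary carbon can be lost to nucleophiles, so work-up must stay neutral and dry. The fallback sets out from 9 and comes back at 11. The same double shift is run without asymmetric induction, using the established achiral catalyst Eu(fod)3 = europium tris(6,6,7,7,8,8,8-heptafluoro-2,2-dimethyl-3,5-octanedionate) (10 mol %) in CHCl3 at 60 °C. It passes through the racemate of ortho-dienone 10 F1 and gives the racemate of 11 F2. The enantiomers are then separated by preparative HPLC on an amylose tris(3,5-dimethylphenylcarbamate) phase (hexane/iPrOH/0.1 % TFA). The (S)-enantiomer is 11; the (R)-enantiomer of 11 F3 is set aside. The assignment is made by comparing optical rotation and ECD with the natural product.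

Step 5. The one-pot coupling can give incomplete aminomethylation (then some ring A homodimer), slow quinone methide formation at 60 °C, or early rearrangement of the prenyl ether if heated harder. The fallback sets out from 6 (with 3 as the second partner) and comes back at 9. It reverses the roles and isolates each stage. 6 is treated with bis(dimethylamino)methane in dioxane at rt to give the Mannich base of 6 F4. This is quaternised with MeI in acetone to the trimethylammonium iodide of 6 F5. With NaHCO3 in MeCN at rt, F5 loses trimethylamine in the cold to give the ring B ortho-quinone methide F6, and 3 adds through its one free ring carbon to give 9.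

Step 2. Base-mediated C-prenylation is known but gives only moderate yields, with di-prenylated and O-prenylated by-products. The fallback sets out from 2 and comes back at 3. 2 is etherified at its 4-OH with prenol, PPh3 and DIAD (as in step 4) to give the 4-O-prenyl ether of 2 F7. The prenyl group is then moved from oxygen to the neighbouring ring carbon by a [1,3] shift on magnesium silicate MgSiO3 (Florisil) in toluene at rt to 60 °C. Both ortho carbons are equivalent, so only 3 can form.

**Further compounds**
F1 | step 6 | racemate of ortho-dienone 10 | O=C1C(Cc2c(O)c(CC=C(C)C)c(O)c(C(=O)C(C)C)c2O)=C(O)C(C(=O)C(C)C)=C(O)C1(C)C(C)(C)C=C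
F2 | step 6 | racemate of 11 | CC(C)=CCc1c(O)c(CC2=C(O)C(CC=C(C)C)(C(=O)C(C)C)C(O)=C(C)C2=O)c(O)c(C(=O)C(C)C)c1O
F3 | step 6 | (R)-enantiomer of 11 | CC(C)=CCc1c(O)c(CC2=C(O)[C@](CC=C(C)C)(C(=O)C(C)C)C(O)=C(C)C2=O)c(O)c(C(=O)C(C)C)c1O
F4 | step 5 | Mannich base of 6, 1-{3-[(dimethylamino)methyl]-2,6-dihydroxy-5-methyl-4-[(3-methylbut-2-en-1-yl)oxy]phenyl}-2-methylpropan-1-one | CC(C)C(=O)c1c(O)c(CN(C)C)c(OCC=C(C)C)c(C)c1O
F5 | step 5 | trimethylammonium iodide of 6 (methiodide of F4) | CC(C)C(=O)c1c(O)c(C[N+](C)(C)C)c(OCC=C(C)C)c(C)c1O.[I-]
F6 | step 5 | ring B ortho-quinone methide, 3-hydroxy-4-methyl-6-methylidene-5-[(3-methylbut-2-en-1-yl)oxy]-2-(2-methylpropanoyl)cyclohexa-2,4-dien-1-one | C=C1C(=O)C(C(=O)C(C)C)=C(O)C(C)=C1OCC=C(C)C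
F7 | step 2 | 4-O-prenyl ether of 2, 1-{2,6-dihydroxy-4-[(3-methylbut-2-en-1-yl)oxy]phenyl}-2-methylpropan-1-one | CC(C)C(=O)c1c(O)cc(OCC=C(C)C)cc1O
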